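The runs come from a simulation for an exercise, and the scatter is random.

- Late in the delta run, an earlier flask of substrate, partner and free catalyst, substrate falls from 45% at 1.50 h to 34% at 2.50 h, far slower than in the first 0.333 h, so I read its end as a balance with both reagents still present.

| flask | substrate | partner | free catalyst | remark | time |
|---|---|---|---|---|---|
| delta | 0.50 M | 0.45 M | 38 mM | run made earlier |  |
| red | 0.50 M | 0.450 M | 25 mM |  | 12 h |
| blue | 1.0 M | 0.300 M | 25 mM |  | 12 h |

delta run (percent of the substrate charged)

| time / h | target / % | substrate / % |
|---|---|---|
| 0.333 | 22 | 73 |
| 0.667 | 35 | 60 |
| 1.00 | 44 | 49 |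
| 1.33 | 46 | 42 |
| 1.50 | 51 | 45 |
| 2.00 | 49 | 39 |
| 2.50 | 56 | 34 |

(each reading ± 2 percentage points)

1. which one finishes higher in amount of target, in percent of the substrate charged ("neither" within 2 percentage points) (red / blue / neither)
2. amount of target at the end, in percent of the substrate charged, red
3. amount of target at the end, in percent of the substrate charged, blue

- candidate steps: substrate + partner <-> target; substrate + partner <-> isomer of the product; target + free catalyst <-> isomer of the product + free catalyst; substrate + free catalyst -> spent catalyst; substrate + partner -> uncatalysed product
- no earlier run changes the charge of free catalyst; that part of a forecast is a guess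

- At the last delta reading, [target] is 0.280 M and [substrate] is 0.170 M. I take [partner] as its charge less the substrate lost, 0.120 M.
- These give 13.7 L mol⁻¹, a reading that carries the scatter. This is my balance quotient, [target]/([substrate][partner]), an apparent equilibrium constant.
- In the first extreme version, the reaction runs until partner, the limiting reagent, is used up. Target then reaches 90.0% in red and 30.0% in blue.
- In the second extreme version, each flask stops at the quotient. Red has the delta charges of substrate and partner, so it returns the last delta reading, 56%.
- In blue, [substrate] stays near 0.700 M, so target outweighs remaining partner 9.61 to one. The delta run also puts 0.179 of reacted substrate elsewhere for each part of target, and with that share blue gives 23.4%.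
- I expect both flasks near the second version and slightly under it, because 12 h is longer than the delta run, which gives side products more time. What the catalyst charge of red and blue does is a guess, since no earlier run changes it.
- The forecast says red, with 62% for red and 24% for blue (“Red clearly finishes higher”), its red above my figure and its blue close to mine.
- The flasks give red, with 52.2% in red and 21.2% in blue.

    substrate + partner ⇌ target (K = 16.0 L mol⁻¹, k = 2.30 L mol⁻¹ h⁻¹)
    substrate + partner ⇌ isomer of the product (K = 5.30 L mol⁻¹, k = 0.140 L mol⁻¹ h⁻¹)
    target + free catalyst ⇌ isomer of the product + free catalyst, rate k3*[free catalyst]*[target] forward; the back reaction follows from the equilibrium constant (k = 0.810 L mol⁻¹ h⁻¹)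
    substrate + free catalyst → spent catalyst (k = 0.0120 L mol⁻¹ h⁻¹)
    substrate + partner → uncatalysed product (k = 0.0690 L mol⁻¹ h⁻¹)

- At 12.0 h, the quotient stands at 16.5 L mol⁻¹ in red and 16.6 L mol⁻¹ in blue. In red, at the charged concentrations, the forward half-life of substrate towards target alone is 0.67 h, far shorter than the 22 h towards uncatalysed product. The neighbour of blue with 1.2 M of partner ends with 65.7% target and a quotient of 16.6 L mol⁻¹.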